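Time is not your difficulty: theta's readings stand still from 12.0 h on, far short of your 6.0 d. The question is how D gets shared out.

| flask | Z | D | remark | time |
|---|---|---|---|---|
| epsilon | 0.63 M | 0.21 M | run made earlier |  |
| theta | 0.21 M | 0.21 M | run made earlier |  |
| amber | 0.42 M | 0.210 M |  | 6.0 d |
| green | 0.42 M | 1.05 M |  | 6.0 d |
| blue | 0.42 M | 1.26 M |  | 6.0 d |

- epsilon (time / h: L / %, E / %, Z / %): 2.50: 30.6, 0, 67.8; 8.00: 29.7, 1.1, 68.0; 12.0: 31.2, 1.1, 67.8; 20.0: 30.5, 0.9, 66.7; 30.0: 31.7, 0, 69.5
- theta (time / h: L / %, E / %, Z / %): 2.50: 58.3, 0, 39.2; 8.00: 74.1, 2.0, 20.1; 12.0: 74.6, 2.6, 18.2; 20.0: 75.0, 1.0, 18.7; 30.0: 76.6, 3.2, 18.3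

(each reading ± 1 percentage point)

* L at the end, in percent of the Z charged, for each flask in turn (amber, green, blue)

I read the stop as D being used up: epsilon's L holds 92.2% of the D charged, and I assume that yield for your flasks. With D as limiting reagent, amber then gets L of 46.1%.

Write z and l for Z and L as fractions of the Z charged. The zero of the scale is chance over 4 like sites: L has 3 free sites against the 4 of Z, so D would take L at 0.750 of its rate on Z. Theta's plateau reads z = 18.8% and l = 75.1%, whereas chance gives l = 39.0%. What has passed beyond L, over what L was exposed to, gives as a reading, with theta's scatter in it, the selectivity factor s, the rate of D on L over its rate on Z at equal amounts: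

s ≈ (1 − z − l) / (ln(1/z) − 1 + z) = 0.0711

l = (z^s − z) / (1 − s)

That is well below chance. For green and blue I count Z as consumed and everything past L as E, carrying 4 D, so l = (4 − uptake)/3. The uptakes of 2.31 and 2.77 equivalents give L of 56.3% in green and 41.0% in blue.

The forecast gives 43%, 41% and 31%, reasoning that “The flat plateaus by about 10 h suggest equilibrium”.

The flasks give 46.1%, 64.8% and 56.7%.

    D + X → Q + G (k = 0.00300 /M/s)
    Z + D → L + G (k = 9.20 × 10⁻⁴ /M/s)
    D + L → X + G (k = 6.10 × 10⁻⁵ /M/s)
    D + Q → E + G (k = 0.00140 /M/s)
    2 D → J (k = 3.70 × 10⁻⁵ /M/s)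

In green, the rate constant of D + L is 0.066 of that of Z + D, far below the chance value, and L stands at 64.8% against 25.1% for chance spreading, with an uptake of 2.00 equiv where I had budgeted 2.31 equivalents. With s and green's Z of 0.0515%, the second line gives 62.8%, and with blue's Z of 0.00684% it gives 54.4% against a simulated L of 56.7%.

The earlier runs and the new flask are calculated with made-up constants, noise included.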